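**Plan**

Retrosynthetic cuts: the C15 acetate and the C18 carboxyl (carried as a benzyl ether and a methyl carbinol); C8–OH/C17 (from an 8-ketone); C1–C10 of ring A; C4–C5 (a [3,3] shift); C9–C11 (reductive alkylation of cyclohexane-1,3-dione).
Forward order: ring B is cyclohexane-1,3-dione carrying the side chain; a dianionic ester-enolate Claisen rearrangement joins C4 to C5 and turns C20 into an exocyclic methylene; ring A is closed last through C1–C10; the C3 and C8 helpers are then removed or converted.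
Enabling feature: C10 is a quaternary ring-fusion carbon whose methyl C20 is the hydrogen-atom adduct of a C10=C20 methylene, and C1 lies five bonds away along C5–C4–C3–C2. A temporary C3 carbonyl makes C1 the tip of a vinyl ketone, so one 6-endo radical conjugate addition forms C1–C10, the angular methyl and ring A together.
Stereochemistry: C13 from methyl hydrogen (R)-3-methylglutarate; C4 and C5 from the carbinol of ethyl (S)-3-hydroxybutanoate through a chelated chair Claisen; C9 by protonation anti to the C5 substituent (confirmed thermodynamically at the 8-ketone); C10 in the key step under control of ring B and C4; C8 by equatorial oxygen capture.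

Key step: step 15

Remark on the chemistry: atoms are labelled by the labdane numbering of the target (C18 = carboxyl carbon on C4, C19 = methyl on C4, C20 = methyl on C10, C17 = methyl on C8). It is assumed that the dianion rearrangement of step 10 passes through the chelated chair, as its simpler congeners do.

**Route**

Step 1
Reactants: 1 (3R)-5-methoxy-3-methyl-5-oxopentanoic acid
Product: 2 methyl (3R)-5-hydroxy-3-methylpentanoate
Conditions: BH3·SMe2, THF, −10 → 25 °C; MeOH quench
Reagents that add atoms: none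
Why: Borane reduces the free carboxylic acid much faster than the ester (chemoselective acid reduction), so the acid end becomes the future C15 carbinol and the stereocentre (future C13) is untouched.

Step 2
Reactants: 2 methyl (3R)-5-hydroxy-3-methylpentanoate
Product: 3 methyl (3R)-5-(benzyloxy)-3-methylpentanoate
Conditions: benzyl 2,2,2-trichloroacetimidate, TfOH (cat.), CH2Cl2/cyclohexane, 0 → 25 °C
Reagents that add atoms: benzyl 2,2,2-trichloroacetimidate, N=C(OCc1ccccc1)C(Cl)(Cl)Cl
Why: Acid-catalysed O-benzylation with the trichloroacetimidate avoids the basic conditions that would lactonise or condense the hydroxy ester.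

Step 3
Reactants: 3 methyl (3R)-5-(benzyloxy)-3-methylpentanoate
Product: 4 (3R)-5-(benzyloxy)-3-methylpentanal
Conditions: i-Bu2AlH, CH2Cl2, −78 °C; aq. potassium sodium tartrate
Reagents that add atoms: none
Why: Low-temperature half-reduction of a methyl ester stops at the tetrahedral aluminate, which should release the aldehyde (future C11) on work-up.

Step 4
Reactants: 4 (3R)-5-(benzyloxy)-3-methylpentanal; 5 cyclohexane-1,3-dione
Product: 7 2-[(3S)-5-(benzyloxy)-3-methylpentyl]cyclohexane-1,3-dione, via alkylidene dione 6 (not isolated)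
Conditions: L-proline (cat.), diethyl 2,6-dimethyl-1,4-dihydropyridine-3,5-dicarboxylate, CH2Cl2, 25 °C
Reagents that add atoms: none
Why: Organocatalytic reductive alkylation (Knoevenagel condensation, then hydride transfer from the dihydropyridine) should give the 2-monoalkyl dione without O-alkylation or double addition, forming the C9–C11 bond.

Step 5
Reactants: 7 2-[(3S)-5-(benzyloxy)-3-methylpentyl]cyclohexane-1,3-dione
Product: 8 2-[(3S)-5-(benzyloxy)-3-methylpentyl]-3-{[tri(propan-2-yl)silyl]oxy}cyclohex-2-en-1-one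
Conditions: i-Pr3SiOTf, Et3N, CH2Cl2, −78 → 0 °C
Reagents that add atoms: triisopropylsilyl trifluoromethanesulfonate, CC(C)[Si](OS(=O)(=O)C(F)(F)F)(C(C)C)C(C)C
Why: O-silylation of the enolised dione differentiates the two carbonyls (C8 masked, C10 free) and keeps C9 trigonal, so that ring B carries no stereocentre before the Claisen step.

Step 6
Reactants: 8 2-[(3S)-5-(benzyloxy)-3-methylpentyl]-3-{[tri(propan-2-yl)silyl]oxy}cyclohex-2-en-1-one
Product: 9 6-[(3S)-5-(benzyloxy)-3-methylpentyl]-5-{[tri(propan-2-yl)silyl]oxy}cyclohexa-1,5-dien-1-yl trifluoromethanesulfonate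
Conditions: LiN(i-Pr)2, THF, −78 °C; then PhNTf2, −78 → 0 °C; aq. NH4Cl
Reagents that add atoms: N-phenylbis(trifluoromethanesulfonimide), O=S(=O)(N(c1ccccc1)S(=O)(=O)C(F)(F)F)C(F)(F)F
Why: Kinetic deprotonation of a 3-oxy-enone occurs at the alpha-prime carbon (C5), as in Stork–Danheiser chemistry, and O-triflation of that enolate should give the dienyl triflate with the C10=C5 double bond.

Step 7
Reactants: 9 6-[(3S)-5-(benzyloxy)-3-methylpentyl]-5-{[tri(propan-2-yl)silyl]oxy}cyclohexa-1,5-dien-1-yl trifluoromethanesulfonate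
Product: 10 {6-[(3S)-5-(benzyloxy)-3-methylpentyl]-5-{[tri(propan-2-yl)silyl]oxy}cyclohexa-1,5-dien-1-yl}methanol
Conditions: Bu3SnCH2OH, Pd(PPh3)4 (cat.), LiCl, 1,4-dioxane, 95 °C
Reagents that add atoms: (tributylstannyl)methanol, CCCC[Sn](CCCC)(CCCC)CO
Why: Stille coupling of the enol triflate with the hydroxymethyl stannane installs C20 as a primary allylic alcohol on the C10=C5 double bond.

Step 8
Reactants: 11 ethyl (3S)-3-hydroxybutanoate
Product: 12 ethyl (2S,3S)-3-hydroxy-2-methylbutanoate
Conditions: LiN(i-Pr)2 (2.2 equiv), THF, −78 → −20 °C; MeI, −78 → 0 °C; aq. NH4Cl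
Reagents that add atoms: iodomethane, CI
Why: Fráter–Seebach alkylation methylates the chelated dianion anti to the carbinol methyl; this supplies C19, and the configuration of the methylated carbon is irrelevant because it is re-enolised in step 10.

Step 9
Reactants: 10 {6-[(3S)-5-(benzyloxy)-3-methylpentyl]-5-{[tri(propan-2-yl)silyl]oxy}cyclohexa-1,5-dien-1-yl}methanol; 12 ethyl (2S,3S)-3-hydroxy-2-methylbutanoate (threefold excess)
Product: 13 {6-[(3S)-5-(benzyloxy)-3-methylpentyl]-5-{[tri(propan-2-yl)silyl]oxy}cyclohexa-1,5-dien-1-yl}methyl (2S,3S)-3-hydroxy-2-methylbutanoate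
Conditions: Ti(OEt)4 (cat.), toluene, 85 °C, ethanol removed under reduced pressure
Reagents that add atoms: none
Why: Titanate-catalysed transesterification is neutral enough for the silyl dienol ether and the beta-hydroxy ester, and should acylate the primary allylic alcohol in preference to the secondary carbinol.

Step 10
Reactants: 13 {6-[(3S)-5-(benzyloxy)-3-methylpentyl]-5-{[tri(propan-2-yl)silyl]oxy}cyclohexa-1,5-dien-1-yl}methyl (2S,3S)-3-hydroxy-2-methylbutanoate
Product: 15 (2S,3S)-2-[(1S)-3-[(3S)-5-(benzyloxy)-3-methylpentyl]-2-methylidene-4-{[tri(propan-2-yl)silyl]oxy}cyclohex-3-en-1-yl]-3-hydroxy-2-methylbutanoic acid, via chelated dilithium dianion 14 (not isolated)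
Conditions: LiN(i-Pr)2 (2.4 equiv), THF, −78 → 25 °C (45 °C if slow); aq. NH4Cl, then citric acid to pH 4
Reagents that add atoms: none
Why: In this dianionic ester-enolate Claisen rearrangement (Ireland–Claisen type) chelation fixes the enolate geometry (carbinol arm cis to OLi) and its face (attack anti to the carbinol methyl), so the chair transition state should give the C4 quaternary and C5 tertiary centres in the required relative and absolute configuration while moving the double bond to C10=C20.

Step 11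
Reactants: 15 (2S,3S)-2-[(1S)-3-[(3S)-5-(benzyloxy)-3-methylpentyl]-2-methylidene-4-{[tri(propan-2-yl)silyl]oxy}cyclohex-3-en-1-yl]-3-hydroxy-2-methylbutanoic acid
Product: 17 (2S,3S)-2-[(1S)-3-[(3S)-5-(benzyloxy)-3-methylpentyl]-2-methylidene-4-{[tri(propan-2-yl)silyl]oxy}cyclohex-3-en-1-yl]-3-(methoxymethoxy)-2-methylbutanoic acid, via methoxymethyl ester 16 (not isolated)
Conditions: MeOCH2Cl, i-Pr2NEt, CH2Cl2, 0 → 25 °C; then MgBr2·OEt2, Et2O, 0 °C; aq. work-up
Reagents that add atoms: chloromethyl methyl ether, COCCl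
Why: Methoxymethylation protects the hindered carbinol as a base-stable acetal for the Wolff–Kishner step, and the acylal-type methoxymethyl ester formed alongside is cleaved selectively by the mild magnesium Lewis acid.

Step 12
Reactants: 17 (2S,3S)-2-[(1S)-3-[(3S)-5-(benzyloxy)-3-methylpentyl]-2-methylidene-4-{[tri(propan-2-yl)silyl]oxy}cyclohex-3-en-1-yl]-3-(methoxymethoxy)-2-methylbutanoic acid
Product: 18 (2S,3S)-2-[(1S,3S)-3-[(3S)-5-(benzyloxy)-3-methylpentyl]-2-methylidene-4-oxocyclohexyl]-3-(methoxymethoxy)-2-methylbutanoic acid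
Conditions: Bu4NF, AcOH, THF, −78 °C
Reagents that add atoms: none
Why: Fluoride unmasks the extended enolate, whose kinetic (deconjugative) protonation occurs at the alpha carbon C9 anti to the pseudo-axial C5 substituent; this should give the beta,gamma-unsaturated ketone with the side chain cis to the C5 substituent and the C10=C20 methylene intact.

Step 13
Reactants: 18 (2S,3S)-2-[(1S,3S)-3-[(3S)-5-(benzyloxy)-3-methylpentyl]-2-methylidene-4-oxocyclohexyl]-3-(methoxymethoxy)-2-methylbutanoic acid
Product: 19 (2S,3S)-2-[(6S,8S)-6-[(3S)-5-(benzyloxy)-3-methylpentyl]-7-methylidene-1,4-dioxaspiro[4.5]decan-8-yl]-3-(methoxymethoxy)-2-methylbutanoic acid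
Conditions: Me3SiOCH2CH2OSiMe3, Me3SiOTf (cat.), CH2Cl2, −78 → −30 °C; pyridine, then aq. work-up
Reagents that add atoms: 1,2-bis(trimethylsilyloxy)ethane, C[Si](C)(C)OCCO[Si](C)(C)C
Why: Noyori ketalisation runs at low temperature without protic acid, so the ketone should be protected without migration of the exocyclic double bond or epimerisation at C9, leaving C8 inert for steps 14 to 16.

Step 14
Reactants: 19 (2S,3S)-2-[(6S,8S)-6-[(3S)-5-(benzyloxy)-3-methylpentyl]-7-methylidene-1,4-dioxaspiro[4.5]decan-8-yl]-3-(methoxymethoxy)-2-methylbutanoic acid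
Product: 21 (4S,5S)-4-[(6S,8S)-6-[(3S)-5-(benzyloxy)-3-methylpentyl]-7-methylidene-1,4-dioxaspiro[4.5]decan-8-yl]-5-(methoxymethoxy)-4-methylhex-1-en-3-one, via acid chloride 20 (not isolated)
Conditions: 1-chloro-N,N,2-trimethylprop-1-en-1-amine, CH2Cl2, 0 → 25 °C; then Bu3SnCH=CH2, Pd2(dba)3 (cat.), tri(2-furyl)phosphine, THF, 45 °C
Reagents that add atoms: tributyl(vinyl)stannane, C=C[Sn](CCCC)(CCCC)CCCC
Why: The hindered acid is converted into its chloride under neutral conditions and acyl Stille coupling then gives the vinyl ketone without organometallic over-addition, which puts C1 and C2 in place and makes C3 the temporary activating carbonyl.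

Step 15
Reactants: 21 (4S,5S)-4-[(6S,8S)-6-[(3S)-5-(benzyloxy)-3-methylpentyl]-7-methylidene-1,4-dioxaspiro[4.5]decan-8-yl]-5-(methoxymethoxy)-4-methylhex-1-en-3-one
Product: 22 (4S,5S,9S,10R,13S,18S)-15-(benzyloxy)-8,8-(ethane-1,2-diyldioxy)-18-(methoxymethoxy)-18-methyl-17-norlabdan-3-one
Conditions: Fe(acac)3 (0.5 equiv), PhSiH3 (2.5 equiv), EtOH/ethylene glycol 5:1, 0.01 M, 60 °C
Reagents that add atoms: none
Why: Fe(acac)3 and PhSiH3 form an iron hydride that transfers a hydrogen atom to C20 of the electron-rich 1,1-disubstituted alkene, creating the C20 methyl and a tertiary radical at C10; this nucleophilic radical adds to C1, the unsubstituted terminus of the vinyl ketone, and the resulting alpha-keto radical is reduced and protonated by ethanol. The closest known reaction type is the iron-catalysed reductive olefin coupling (a hydrogen-atom-transfer-initiated Giese addition) in its intramolecular form. Ring A is closed in the 6-endo-trig mode, because the 5-exo alternative would require attack at the alpha carbon C2 against the polarity of the acceptor. The new stereocentre C10 is set by the substrate: ring B should react as the chair with the C5 and C9 substituents equatorial, and bond formation from the equatorial direction (C20 becoming axial) gives the trans-decalin, in which only the methyl groups C19 and C20 become syn-axial, whereas the cis mode would place the larger C18 arm syn-axial to C20 and C6 axial on ring A. The step needs hydrogen-atom transfer to the methylene and not to the vinyl ketone, which the electron-poor character of the latter should secure, and ring closure faster than reduction of the radical, which the six-membered transition state and high dilution favour. C4, C5 and C9 are not touched.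

Step 16
Reactants: 22 (4S,5S,9S,10R,13S,18S)-15-(benzyloxy)-8,8-(ethane-1,2-diyldioxy)-18-(methoxymethoxy)-18-methyl-17-norlabdan-3-one
Product: 24 (4S,5S,9S,10R,13S,18S)-15-(benzyloxy)-8,8-(ethane-1,2-diyldioxy)-18-(methoxymethoxy)-18-methyl-17-norlabdane, via C3 hydrazone 23 (not isolated)
Conditions: N2H4·H2O, KOH, diethylene glycol, 130 °C then 200 °C
Reagents that add atoms: none
Why: Wolff–Kishner reduction (Huang-Minlon conditions) removes the helper carbonyl at C3; the alpha carbon C4 is quaternary, so neither epimerisation nor beta-elimination of the acetal oxygen can occur, and the ketal, the acetal and the benzyl ether are stable to hot base.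

Step 17
Reactants: 24 (4S,5S,9S,10R,13S,18S)-15-(benzyloxy)-8,8-(ethane-1,2-diyldioxy)-18-(methoxymethoxy)-18-methyl-17-norlabdane
Product: 25 (4S,5S,9S,10R,13S,18S)-15-(benzyloxy)-18-hydroxy-18-methyl-17-norlabdan-8-one
Conditions: 2 M HCl (aq.), THF/MeOH, 50 °C
Reagents that add atoms: water, O
Why: Aqueous acid hydrolyses the dioxolane and the methoxymethyl ether in one operation, and C9 next to the liberated ketone is free to settle in the equatorial configuration.

Step 18
Reactants: 25 (4S,5S,9S,10R,13S,18S)-15-(benzyloxy)-18-hydroxy-18-methyl-17-norlabdan-8-one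
Product: 26 (4S,5S,9R,10S,13S,18S)-15-(benzyloxy)-18-methyllabd-8(17)-en-18-ol
Conditions: Ph3PCH3Br, KOt-Bu, toluene, 25 → 90 °C
Reagents that add atoms: methyltriphenylphosphonium bromide, C[P+](c1ccccc1)(c1ccccc1)c1ccccc1.[Br-]
Why: Wittig methylenation of the hindered 8-ketone introduces C17; the basic medium should equilibrate C9 to the equatorial side chain before olefination, and the free carbinol is tolerated as its alkoxide (the changed descriptors at C9 and C10 reflect priority changes only).

Step 19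
Reactants: 26 (4S,5S,9R,10S,13S,18S)-15-(benzyloxy)-18-methyllabd-8(17)-en-18-ol
Product: 27 (4S,5S,8S,9S,10R,13S,18S)-15-(benzyloxy)-18-methyllabdane-8,18-diol
Conditions: Mn(dpm)3 (cat.), PhSiH3, O2 (1 atm), i-PrOH/CH2Cl2, 0 → 25 °C
Reagents that add atoms: dioxygen, O=O
Why: In this Mukaiyama hydration hydrogen-atom transfer to C17 gives the tertiary C8 radical, which should capture oxygen on the equatorial face away from the axial C20 methyl, placing the 8-hydroxyl trans to C20 and to the C9 chain.

Step 20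
Reactants: 27 (4S,5S,8S,9S,10R,13S,18S)-15-(benzyloxy)-18-methyllabdane-8,18-diol
Product: 30 (4S,5S,8S,9S,10R,13S)-15-(benzyloxy)-8-hydroxylabdan-18-oic acid, via methyl ketone 28 (not isolated), via tribromomethyl ketone 29 (not isolated)
Conditions: Br2, NaOH, H2O/1,4-dioxane, 0 → 25 °C; Na2SO3; HCl to pH 3
Reagents that add atoms: sodium hydroxide, [Na+].[OH-]
Why: In the haloform reaction of a methyl carbinol, hypobromite oxidises the secondary alcohol to the methyl ketone and tribrominates the methyl, and hydroxide then cleaves the tribromoketone, which excises the extra carbon and leaves the C18 carboxylic acid on the non-enolisable quaternary C4.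

Step 21
Reactants: 30 (4S,5S,8S,9S,10R,13S)-15-(benzyloxy)-8-hydroxylabdan-18-oic acid
Product: 31 (4S,5S,8S,9S,10R,13S)-8,15-dihydroxylabdan-18-oic acid
Conditions: H2 (1 atm), Pd/C (palladium on carbon), EtOAc, 25 °C
Reagents that add atoms: none
Why: Hydrogenolysis of the benzyl ether frees the C15 alcohol, and no other reducible group remains.

Step 22
Reactants: 31 (4S,5S,8S,9S,10R,13S)-8,15-dihydroxylabdan-18-oic acid
Product: 32 (4S,5S,8S,9S,10R,13S)-15-(acetyloxy)-8-hydroxylabdan-18-oic acid
Conditions: Ac2O, pyridine, 0 → 25 °C; then H2O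
Reagents that add atoms: acetic anhydride, CC(=O)OC(C)=O
Why: Acetylation of the primary alcohol is far faster than that of the tertiary 8-hydroxyl, and any mixed anhydride at the hindered acid is hydrolysed on aqueous work-up.

**Compound list**

1 | (3R)-5-methoxy-3-methyl-5-oxopentanoic acid (methyl hydrogen (R)-3-methylglutarate) | OC(=O)C[C@@H](C)CC(=O)OC | starting material
2 | methyl (3R)-5-hydroxy-3-methylpentanoate | OCC[C@@H](C)CC(=O)OC | intermediate
3 | methyl (3R)-5-(benzyloxy)-3-methylpentanoate | c1ccccc1COCC[C@@H](C)CC(=O)OC | intermediate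
4 | (3R)-5-(benzyloxy)-3-methylpentanal | c1ccccc1COCC[C@@H](C)CC=O | intermediate
5 | cyclohexane-1,3-dione | O=C1CCCC(=O)C1 | starting material
6 | 2-[(3S)-5-(benzyloxy)-3-methylpentylidene]cyclohexane-1,3-dione | O=C1CCCC(=O)C1=CC[C@H](C)CCOCc1ccccc1 | intermediate
7 | 2-[(3S)-5-(benzyloxy)-3-methylpentyl]cyclohexane-1,3-dione | O=C1CCCC(=O)C1CC[C@H](C)CCOCc1ccccc1 | intermediate
8 | 2-[(3S)-5-(benzyloxy)-3-methylpentyl]-3-{[tri(propan-2-yl)silyl]oxy}cyclohex-2-en-1-one | O=C1CCCC(O[Si](C(C)C)(C(C)C)C(C)C)=C1CC[C@H](C)CCOCc1ccccc1 | intermediate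
9 | 6-[(3S)-5-(benzyloxy)-3-methylpentyl]-5-{[tri(propan-2-yl)silyl]oxy}cyclohexa-1,5-dien-1-yl trifluoromethanesulfonate | FC(F)(F)S(=O)(=O)OC1=CCCC(O[Si](C(C)C)(C(C)C)C(C)C)=C1CC[C@H](C)CCOCc1ccccc1 | intermediate
10 | {6-[(3S)-5-(benzyloxy)-3-methylpentyl]-5-{[tri(propan-2-yl)silyl]oxy}cyclohexa-1,5-dien-1-yl}methanol | OCC1=CCCC(O[Si](C(C)C)(C(C)C)C(C)C)=C1CC[C@H](C)CCOCc1ccccc1 | intermediate
11 | ethyl (3S)-3-hydroxybutanoate | CCOC(=O)C[C@H](C)O | starting material
12 | ethyl (2S,3S)-3-hydroxy-2-methylbutanoate | CCOC(=O)[C@@H](C)[C@H](C)O | intermediate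
13 | {6-[(3S)-5-(benzyloxy)-3-methylpentyl]-5-{[tri(propan-2-yl)silyl]oxy}cyclohexa-1,5-dien-1-yl}methyl (2S,3S)-3-hydroxy-2-methylbutanoate | C[C@H](O)[C@H](C)C(=O)OCC1=CCCC(O[Si](C(C)C)(C(C)C)C(C)C)=C1CC[C@H](C)CCOCc1ccccc1 | intermediate
14 | chelated dilithium alkoxide enolate of 13 (carbinol arm cis to the enolate oxygen) | [Li+].[Li+].C[C@H]([O-])/C(C)=C(\[O-])OCC1=CCCC(O[Si](C(C)C)(C(C)C)C(C)C)=C1CC[C@H](C)CCOCc1ccccc1 | intermediate
15 | (2S,3S)-2-[(1S)-3-[(3S)-5-(benzyloxy)-3-methylpentyl]-2-methylidene-4-{[tri(propan-2-yl)silyl]oxy}cyclohex-3-en-1-yl]-3-hydroxy-2-methylbutanoic acid | C[C@H](O)[C@@](C)(C(=O)O)[C@H]1CCC(O[Si](C(C)C)(C(C)C)C(C)C)=C(CC[C@H](C)CCOCc2ccccc2)C1=C | intermediate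
16 | methoxymethyl ester of 17 | C[C@H](OCOC)[C@@](C)(C(=O)OCOC)[C@H]1CCC(O[Si](C(C)C)(C(C)C)C(C)C)=C(CC[C@H](C)CCOCc2ccccc2)C1=C | intermediate
17 | (2S,3S)-2-[(1S)-3-[(3S)-5-(benzyloxy)-3-methylpentyl]-2-methylidene-4-{[tri(propan-2-yl)silyl]oxy}cyclohex-3-en-1-yl]-3-(methoxymethoxy)-2-methylbutanoic acid | C[C@H](OCOC)[C@@](C)(C(=O)O)[C@H]1CCC(O[Si](C(C)C)(C(C)C)C(C)C)=C(CC[C@H](C)CCOCc2ccccc2)C1=C | intermediate
18 | (2S,3S)-2-[(1S,3S)-3-[(3S)-5-(benzyloxy)-3-methylpentyl]-2-methylidene-4-oxocyclohexyl]-3-(methoxymethoxy)-2-methylbutanoic acid | c1ccccc1COCC[C@@H](C)CC[C@H]1C(=C)[C@@H]([C@](C)(C(=O)O)[C@H](C)OCOC)CCC1=O | intermediate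
19 | (2S,3S)-2-[(6S,8S)-6-[(3S)-5-(benzyloxy)-3-methylpentyl]-7-methylidene-1,4-dioxaspiro[4.5]decan-8-yl]-3-(methoxymethoxy)-2-methylbutanoic acid | c1ccccc1COCC[C@@H](C)CC[C@H]1C(=C)[C@@H]([C@](C)(C(=O)O)[C@H](C)OCOC)CCC12OCCO2 | intermediate
20 | acid chloride of 19 | c1ccccc1COCC[C@@H](C)CC[C@H]1C(=C)[C@@H]([C@](C)(C(Cl)=O)[C@H](C)OCOC)CCC12OCCO2 | intermediate
21 | (4S,5S)-4-[(6S,8S)-6-[(3S)-5-(benzyloxy)-3-methylpentyl]-7-methylidene-1,4-dioxaspiro[4.5]decan-8-yl]-5-(methoxymethoxy)-4-methylhex-1-en-3-one | c1ccccc1COCC[C@@H](C)CC[C@H]1C(=C)[C@@H]([C@](C)(C(=O)C=C)[C@H](C)OCOC)CCC12OCCO2 | intermediate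
22 | (4S,5S,9S,10R,13S,18S)-15-(benzyloxy)-8,8-(ethane-1,2-diyldioxy)-18-(methoxymethoxy)-18-methyl-17-norlabdan-3-one | c1ccccc1COCC[C@@H](C)CC[C@H]1[C@]2(C)CCC(=O)[C@](C)([C@H](C)OCOC)[C@H]2CCC13OCCO3 | intermediate
23 | C3 hydrazone of 22 | c1ccccc1COCC[C@@H](C)CC[C@H]1[C@]2(C)CCC(=NN)[C@](C)([C@H](C)OCOC)[C@H]2CCC13OCCO3 | intermediate
24 | (4S,5S,9S,10R,13S,18S)-15-(benzyloxy)-8,8-(ethane-1,2-diyldioxy)-18-(methoxymethoxy)-18-methyl-17-norlabdane | c1ccccc1COCC[C@@H](C)CC[C@H]1[C@]2(C)CCC[C@](C)([C@H](C)OCOC)[C@H]2CCC13OCCO3 | intermediate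
25 | (4S,5S,9S,10R,13S,18S)-15-(benzyloxy)-18-hydroxy-18-methyl-17-norlabdan-8-one | c1ccccc1COCC[C@@H](C)CC[C@H]1[C@]2(C)CCC[C@](C)([C@H](C)O)[C@H]2CCC1=O | intermediate
26 | (4S,5S,9R,10S,13S,18S)-15-(benzyloxy)-18-methyllabd-8(17)-en-18-ol | c1ccccc1COCC[C@@H](C)CC[C@H]1[C@]2(C)CCC[C@](C)([C@H](C)O)[C@H]2CCC1=C | intermediate
27 | (4S,5S,8S,9S,10R,13S,18S)-15-(benzyloxy)-18-methyllabdane-8,18-diol | c1ccccc1COCC[C@@H](C)CC[C@H]1[C@]2(C)CCC[C@](C)([C@H](C)O)[C@H]2CC[C@]1(C)O | intermediate
28 | (4S,5S,8S,9S,10R,13S)-15-(benzyloxy)-8-hydroxy-18-methyllabdan-18-one | c1ccccc1COCC[C@@H](C)CC[C@H]1[C@]2(C)CCC[C@](C)(C(C)=O)[C@H]2CC[C@]1(C)O | intermediate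
29 | (4S,5S,8S,9S,10R,13S)-15-(benzyloxy)-8-hydroxy-18-(tribromomethyl)labdan-18-one | c1ccccc1COCC[C@@H](C)CC[C@H]1[C@]2(C)CCC[C@](C)(C(=O)C(Br)(Br)Br)[C@H]2CC[C@]1(C)O | intermediate
30 | (4S,5S,8S,9S,10R,13S)-15-(benzyloxy)-8-hydroxylabdan-18-oic acid | c1ccccc1COCC[C@@H](C)CC[C@H]1[C@]2(C)CCC[C@](C)(C(=O)O)[C@H]2CC[C@]1(C)O | intermediate
31 | (4S,5S,8S,9S,10R,13S)-8,15-dihydroxylabdan-18-oic acid | OCC[C@@H](C)CC[C@H]1[C@]2(C)CCC[C@](C)(C(=O)O)[C@H]2CC[C@]1(C)O | intermediate
32 | (4S,5S,8S,9S,10R,13S)-15-(acetyloxy)-8-hydroxylabdan-18-oic acid | CC(=O)OCC[C@@H](C)CC[C@H]1[C@]2(C)CCC[C@](C)(C(=O)O)[C@H]2CC[C@]1(C)O | target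

**Step count**

Total steps: 22. Longest linear sequence: 21 (steps 1 to 7 and 9 to 22; step 8 is a one-step branch).

**Steps most likely to fail**

Step 15. The iron hydride may reduce the vinyl ketone, or isomerise or saturate the methylene by reversible hydrogen-atom transfer, faster than the ring closes.

Step 10. The fully substituted dianion may fragment by retro-aldol cleavage, or rearrange through a poorly organised transition state, before the [3,3] shift. The fallback replaces the dianionic rearrangement by a neutral Ireland–Claisen rearrangement; it sets out from 13 and returns at 15. The chelated dianion is trapped at −78 °C with Me3SiCl as the bis(trimethylsilyl) ketene acetal F1, which keeps the geometry of the chelate. Warming rearranges it to the bis-silyl acid derivative F2, and mild acidic work-up removes both silyl groups to give 15. Facial control then rests on allylic strain about the C18 stereocentre and not on the chelate, so the C4/C5 diastereomers would have to be checked and separated if needed.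

Step 19. Oxygen capture by the planar C8 radical may show poor facial selectivity. The fallback is the polar two-step hydration; it sets out from 26 and returns at 27. Epoxidation with mCPBA (NaHCO3, CH2Cl2) from the face opposite the axial C20 methyl should give the 8,17-epoxide F3, and LiAlH4 in THF opens it at the primary carbon C17 to give 27.

Further compounds
F1 | step 10 | bis(trimethylsilyl) derivative of dianion 14 (silyl ketene acetal and silyl ether) | C[C@H](O[Si](C)(C)C)/C(C)=C(\O[Si](C)(C)C)OCC1=CCCC(O[Si](C(C)C)(C(C)C)C(C)C)=C1CC[C@H](C)CCOCc1ccccc1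
F2 | step 10 | trimethylsilyl ester and trimethylsilyl ether of 15 | C[C@H](O[Si](C)(C)C)[C@@](C)(C(=O)O[Si](C)(C)C)[C@H]1CCC(O[Si](C(C)C)(C(C)C)C(C)C)=C(CC[C@H](C)CCOCc2ccccc2)C1=C
F3 | step 19 | 8,17-epoxide of 26 with the oxygen on the face opposite C20 | c1ccccc1COCC[C@@H](C)CC[C@H]1[C@]2(C)CCC[C@](C)([C@H](C)O)[C@H]2CC[C@@]13CO3
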